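**Assumption:** the heptane chain is numbered C1 (carbon bearing the 4-hydroxy-3,5-dimethoxyphenyl "syringyl" ring) to C7 (carbon bearing the 4-hydroxy-3-methoxyphenyl "guaiacyl" ring); the target SMILES decodes as the all-cis (2S,4R,6S)-oxan-4-ol; the boron chelates of step 1 are mixed borate species and are drawn as the simplest 1:1 dibutoxyboron diketonates.

## Retrosynthetic overview

1. The oxane is the only ring and is formed last: the syringyl arm of the open-chain (3S,5S)-diol is dehydrogenated to a p-quinone methide, and the C5 hydroxyl captures it to form the C1–O bond, as in the presumed biogenesis. This sets C1 (ring C2).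
2. The (3S,5S)-anti-diol comes from the 1,3-diketone by one double asymmetric hydrogenation, which sets C3 and C5.
3. The 1,3-diketone comes from the unsymmetrical curcuminoid by hydrogenation of both alkenes.
4. The curcuminoid comes from acetylacetone, vanillin and syringaldehyde by two sequential boron-templated aldol condensations.
5. No protecting groups are used.

## Route

Step 1
Reactants: 1 pentane-2,4-dione (acetylacetone); 2 vanillin (4-hydroxy-3-methoxybenzaldehyde)
Product: 5 feruloylacetone [(E)-6-(4-hydroxy-3-methoxyphenyl)hex-5-ene-2,4-dione], via boron chelate of acetylacetone 3 (not isolated), via boron chelate of feruloylacetone 4 (not isolated)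
Conditions: 1 (3 equiv), B2O3 (2 equiv), EtOAc, 80 °C; 2 (1 equiv), B(OBu)3 (1 equiv), n-BuNH2 (0.3 equiv, slow addition), 80 °C; then 0.4 M aq HCl, 60 °C
Reagents that add atoms: none
Why: Boron-templated aldol condensation (Pabon curcuminoid synthesis): chelation as 3 masks the central CH2 and directs condensation to a terminal methyl, excess 1 limits reaction to one arm, and dehydration gives the E-alkene; no stereocentre is formed.

Step 2
Reactants: 5 feruloylacetone; 6 syringaldehyde (4-hydroxy-3,5-dimethoxybenzaldehyde)
Product: 9 unsymmetrical curcuminoid [(1E,6E)-1-(4-hydroxy-3,5-dimethoxyphenyl)-7-(4-hydroxy-3-methoxyphenyl)hepta-1,6-diene-3,5-dione], via difluoroboron chelate of feruloylacetone 7 (not isolated), via difluoroboron chelate of the curcuminoid 8 (not isolated)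
Conditions: 5 (1 equiv), BF3·OEt2 (1.1 equiv), toluene–EtOAc, 65 °C, 2 h; 6 (1.1 equiv), n-BuNH2 (0.4 equiv, slow addition), 65 °C; then Na2C2O4 (3 equiv), MeOH–H2O (4:1), 65 °C
Reagents that add atoms: none
Why: Boron-templated aldol condensation on a difluoroboron diketonate: BF3·OEt2 converts the enolised diketone of 5 into chelate 7 under anhydrous conditions, which masks the central CH2 and acidifies the one remaining terminal methyl, so the amine-catalysed condensation with 6 and dehydration give the E,E-dienedione chelate 8 under thermodynamic control, and oxalate-buffered hydrolysis near pH 6 releases 9 without exposing the base-sensitive curcuminoid to strong base; no stereocentre is formed.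

Step 3
Reactants: 9 unsymmetrical curcuminoid
Product: 12 tetrahydro diketone [1-(4-hydroxy-3,5-dimethoxyphenyl)-7-(4-hydroxy-3-methoxyphenyl)heptane-3,5-dione], via syringyl-side enedione 10 (not isolated), via guaiacyl-side enedione 11 (not isolated)
Conditions: H2 (1 atm), 10% Pd/C, EtOAc, rt, stopped after 2 equiv H2
Reagents that add atoms: none
Why: Heterogeneous catalytic hydrogenation saturates the two styryl C=C bonds much faster than the enolised 1,3-diketone or the arenes (the curcumin to tetrahydrocurcumin selectivity); no stereocentre is formed.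

Step 4
Reactants: 12 tetrahydro diketone
Product: 15 (3S,5S)-1-(4-hydroxy-3,5-dimethoxyphenyl)-7-(4-hydroxy-3-methoxyphenyl)heptane-3,5-diol, via 5-hydroxy-3-ketone 13 (not isolated), via 3-hydroxy-5-ketone 14 (not isolated)
Conditions: RuCl2[(S)-BINAP] (1 mol %), H2 (50 atm), MeOH, 50 °C, 48 h
Reagents that add atoms: none
Why: Noyori asymmetric hydrogenation of a 1,3-diketone: the (S)-BINAP ruthenium hydride reduces each chelated carbonyl from the same enantioface under catalyst control (the sense that gives (S,S)-pentane-2,4-diol from acetylacetone), so the (S)-hydroxy ketones 13 and 14 form first and both converge on the anti (3S,5S)-diol, with most of the minor enantiomer diverted into the separable syn diol.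

Step 5
Reactants: 15 (3S,5S)-diol
Product: 17 (2S,4R,6S)-2-(4-hydroxy-3,5-dimethoxyphenyl)-6-[2-(4-hydroxy-3-methoxyphenyl)ethyl]oxan-4-ol (target), via syringyl p-quinone methide 16 (not isolated)
Conditions: DDQ (1.0 equiv, added over 1 h), MeCN (0.02 M), −20 °C to 0 °C; aq NaHCO3 work-up
Reagents that add atoms: none
Why: Proposed new method: DDQ should preferentially attack the more electron-rich ring (three oxygen donors, lower oxidation potential than the guaiacyl ring) and abstract the C1 benzylic hydride to give p-quinone methide 16, which the C5 hydroxyl captures by 6-exo attack (the C3 hydroxyl could only close an oxetane) through a chair transition state with the C3 hydroxyl, the C5 side chain and the arylidene terminus all equatorial, so the new centre is set cis to both existing centres by substrate control, and the closure is reversible under the acidic hydroquinone so the all-equatorial isomer is also the thermodynamic product; the closest known reaction type is DDQ dehydrogenation of p-alkylphenols to p-quinone methides with intramolecular hydroxyl capture, as used for aryltetrahydrofuran lignans.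

## Compound list

1 | pentane-2,4-dione (acetylacetone) | CC(=O)CC(C)=O | starting material
2 | vanillin | COc1cc(C=O)ccc1O | starting material
3 | dibutoxyboron chelate of the acetylacetone enolate | CC1=CC(C)=[O+][B-](OCCCC)(OCCCC)O1 | intermediate
4 | dibutoxyboron chelate of feruloylacetone | COc1cc(/C=C/C2=CC(C)=[O+][B-](OCCCC)(OCCCC)O2)ccc1O | intermediate
5 | feruloylacetone, (E)-6-(4-hydroxy-3-methoxyphenyl)hex-5-ene-2,4-dione | COc1cc(/C=C/C(=O)CC(C)=O)ccc1O | intermediate
6 | syringaldehyde | COc1cc(C=O)cc(OC)c1O | starting material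
7 | difluoroboron chelate of feruloylacetone | COc1cc(/C=C/C2=CC(C)=[O+][B-](F)(F)O2)ccc1O | intermediate
8 | difluoroboron chelate of curcuminoid 9 | COc1cc(/C=C/C2=CC(/C=C/c3cc(OC)c(O)c(OC)c3)=[O+][B-](F)(F)O2)ccc1O | intermediate
9 | (1E,6E)-1-(4-hydroxy-3,5-dimethoxyphenyl)-7-(4-hydroxy-3-methoxyphenyl)hepta-1,6-diene-3,5-dione | COc1cc(/C=C/C(=O)CC(=O)/C=C/c2cc(OC)c(O)c(OC)c2)ccc1O | intermediate
10 | (1E)-1-(4-hydroxy-3,5-dimethoxyphenyl)-7-(4-hydroxy-3-methoxyphenyl)hept-1-ene-3,5-dione | COc1cc(CCC(=O)CC(=O)/C=C/c2cc(OC)c(O)c(OC)c2)ccc1O | intermediate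
11 | (1E)-7-(4-hydroxy-3,5-dimethoxyphenyl)-1-(4-hydroxy-3-methoxyphenyl)hept-1-ene-3,5-dione | COc1cc(/C=C/C(=O)CC(=O)CCc2cc(OC)c(O)c(OC)c2)ccc1O | intermediate
12 | 1-(4-hydroxy-3,5-dimethoxyphenyl)-7-(4-hydroxy-3-methoxyphenyl)heptane-3,5-dione | COc1cc(CCC(=O)CC(=O)CCc2cc(OC)c(O)c(OC)c2)ccc1O | intermediate
13 | (5S)-5-hydroxy-1-(4-hydroxy-3,5-dimethoxyphenyl)-7-(4-hydroxy-3-methoxyphenyl)heptan-3-one | COc1cc(CC[C@H](O)CC(=O)CCc2cc(OC)c(O)c(OC)c2)ccc1O | intermediate
14 | (5S)-5-hydroxy-7-(4-hydroxy-3,5-dimethoxyphenyl)-1-(4-hydroxy-3-methoxyphenyl)heptan-3-one | COc1cc(CCC(=O)C[C@@H](O)CCc2cc(OC)c(O)c(OC)c2)ccc1O | intermediate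
15 | (3S,5S)-1-(4-hydroxy-3,5-dimethoxyphenyl)-7-(4-hydroxy-3-methoxyphenyl)heptane-3,5-diol (anti) | COc1cc(CC[C@H](O)C[C@@H](O)CCc2cc(OC)c(O)c(OC)c2)ccc1O | intermediate
16 | 4-[(3S,5S)-3,5-dihydroxy-7-(4-hydroxy-3-methoxyphenyl)heptylidene]-2,6-dimethoxycyclohexa-2,5-dien-1-one | COc1cc(CC[C@H](O)C[C@@H](O)CC=C2C=C(OC)C(=O)C(OC)=C2)ccc1O | intermediate
17 | (2S,4R,6S)-2-(4-hydroxy-3,5-dimethoxyphenyl)-6-[2-(4-hydroxy-3-methoxyphenyl)ethyl]oxan-4-ol, all-cis | COc1cc(CC[C@H]2C[C@@H](O)C[C@@H](c3cc(OC)c(O)c(OC)c3)O2)ccc1O | target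

## Step count and risks

Total step count: 5. Longest linear sequence: 5 steps (1 and 2 to 17).

**Step 5 (highest risk).** Both arms carry a p-hydroxybenzylic CH2, so DDQ may also dehydrogenate C7 of the guaiacyl arm, which would close the regioisomeric oxane through the C3 hydroxyl. The product can also be over-oxidised. The fallback makes the oxidation regiospecific by design; it sets out from 15 and comes back at 17. TIPSCl (1.05 equiv) and imidazole in DMF at 0 °C silylate the guaiacyl phenol (one ortho substituent) in preference to the doubly ortho-flanked syringyl phenol and the secondary alcohols. This gives (3S,5S)-1-(4-hydroxy-3,5-dimethoxyphenyl)-7-{3-methoxy-4-[(triisopropylsilyl)oxy]phenyl}heptane-3,5-diol F1. DDQ in MeCN can now form a quinone methide only on the ring with the free phenol, giving 4-[(3S,5S)-3,5-dihydroxy-7-{3-methoxy-4-[(triisopropylsilyl)oxy]phenyl}heptylidene]-2,6-dimethoxycyclohexa-2,5-dien-1-one F2. F2 closes in the flask to (2S,4R,6S)-2-(4-hydroxy-3,5-dimethoxyphenyl)-6-(2-{3-methoxy-4-[(triisopropylsilyl)oxy]phenyl}ethyl)oxan-4-ol F3. Bu4NF in THF at 0 °C removes the silyl group and returns 17.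

**Step 1.** Mono-condensation competes with double condensation to curcumin, and yields are typically moderate. The fallback replaces the templated aldol by an acylation that cannot over-react; it sets out from 2 and comes back at 5. Claisen–Schmidt condensation of 2 with acetone (aq NaOH, rt) gives dehydrozingerone, (E)-4-(4-hydroxy-3-methoxyphenyl)but-3-en-2-one F4, whose only enolisable position is the methyl group. Claisen acylation of its sodium dianion with ethyl acetate (NaH 3.5 equiv, EtOAc, THF, reflux, acidic work-up) gives 5.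

**Step 4.** Catalyst control in the second reduction may give too much syn diol, or the double reduction may stall. The fallback sets the second centre by substrate control; it sets out from 12 and comes back at 15. The RuCl2[(S)-BINAP] hydrogenation is run mildly (4 atm, 25 °C) and stopped after one equivalent of H2 to isolate the (S)-hydroxy ketones 13 and 14 as a mixture. Me4NBH(OAc)3 in MeCN–AcOH at −30 °C (Evans–Saksena reduction, intramolecular hydride delivery, 1,3-anti) then takes both regioisomers to 15. This fallback makes no compound outside the compound list (none F0).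

## Further compounds

F1 | step 5 | (3S,5S)-1-(4-hydroxy-3,5-dimethoxyphenyl)-7-{3-methoxy-4-[(triisopropylsilyl)oxy]phenyl}heptane-3,5-diol | COc1cc(CC[C@H](O)C[C@@H](O)CCc2cc(OC)c(O)c(OC)c2)ccc1O[Si](C(C)C)(C(C)C)C(C)C
F2 | step 5 | 4-[(3S,5S)-3,5-dihydroxy-7-{3-methoxy-4-[(triisopropylsilyl)oxy]phenyl}heptylidene]-2,6-dimethoxycyclohexa-2,5-dien-1-one | COc1cc(CC[C@H](O)C[C@@H](O)CC=C2C=C(OC)C(=O)C(OC)=C2)ccc1O[Si](C(C)C)(C(C)C)C(C)C
F3 | step 5 | (2S,4R,6S)-2-(4-hydroxy-3,5-dimethoxyphenyl)-6-(2-{3-methoxy-4-[(triisopropylsilyl)oxy]phenyl}ethyl)oxan-4-ol | COc1cc(CC[C@H]2C[C@@H](O)C[C@@H](c3cc(OC)c(O)c(OC)c3)O2)ccc1O[Si](C(C)C)(C(C)C)C(C)C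
F4 | step 1 | dehydrozingerone, (E)-4-(4-hydroxy-3-methoxyphenyl)but-3-en-2-one | COc1cc(/C=C/C(C)=O)ccc1O
F0 | step 4 | none | none
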